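- Ring, open dimer and isomer of the product together hold the charge: in the noon run they sum to 98.9 % at 10.0 h and 100 % at 48.0 h.

| flask | substrate | remark | time |
|---|---|---|---|
| noon | 0.33 M | run made earlier |  |
| dawn | 1.2 M | run made earlier |  |
| Saturday's | 0.25 M |  | 3.0 d |
| Sunday's | 0.50 M |  | 3.0 d |
| Wednesday's | 1.0 M |  | 3.0 d |

- noon (time / h: ring / %, open dimer / %, isomer of the product / %): 10.0: 23.5, 74.0, 1.4; 20.0: 21.8, 73.5, 3.3; 30.0: 20.4, 73.2, 5.7; 40.0: 22.9, 74.0, 5.5; 48.0: 22.1, 71.9, 6.0
- dawn (time / h: ring / %, open dimer / %, isomer of the product / %): 4.00: 9.5, 87.5, 0; 8.00: 9.3, 90.3, 0; 15.0: 10.4, 88.6, 1.3; 25.0: 8.7, 88.5, 2.2; 48.0: 8.9, 87.5, 3.3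

(scatter of a reading: 1 percentage point)

1. share of ring in all that became ring or open dimer or isomer of the product for Saturday's, Sunday's, Wednesday's, in this order
2. how that number moves from the first to the last of them (falls all the way / rises, then falls / falls, then rises / rises all the way / hardly changes)

- percentages count the substrate that a species holds: one open dimer counts as two
- the numbers in the tables scatter with a standard deviation of 1 percentage point
- "hardly changes" means that all values lie within two and a half points (for a concentration: within two and a half percent of the largest)

- With ring closure as the sole step, each substrate molecule ends as ring, so the ring share stands at the whole charge.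
- Add dimerisation, and each molecule meets a fork. With a fraction u of the charge left, its chance of closing is one over one plus a times u, where a, the selectivity factor, is substrate used by dimerisation over substrate used by closure at the start.
- Averaging that chance over the emptying flask gives the ring channel, ring plus isomer of the product: the logarithm of one plus a, divided by a.
- The noon run's open dimer reads from 74.0 % to 71.9 %, so the mean of its complement gives that run's ring channel, 26.7 %.
- Solving for a by repeated substitution and dividing by the noon charge gives the fork constant b, which is a per unit of charge concentration: 25.4 M⁻¹.
- As a check, b gives the dawn run a ring channel of 11.3 %, and the dawn run's mean open dimer leaves 11.5 %.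
- For the asked flasks, b gives ring channels of 31.4 %, 20.6 % and 12.9 %.
- Add the isomer of the product, which draws on the ring channel without changing its size. The noon run's last three readings give isomer over ring as 0.263.
- No run reaches the asked time of 3.0 d, so this reckoning assumes the ratio read at 30.0 h to 48.0 h for each asked flask, and ring then keeps 79.2 % of the channel.
- This reckoning therefore gives ring at 24.9 %, 16.3 % and 10.2 %, falling with charge.
- The forecast, reckoned separately, gives 25 %, 16.7 % and 10.4 %, so falls all the way, on the ground of “first-order ring closure competing with second-order dimerisation”.
- The flasks give 23.8 %, 15.6 % and 9.75 %, so falls all the way.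

    substrate → ring (k = 1.04 h⁻¹)
    2 substrate → open dimer (k = 15.4 M⁻¹ h⁻¹)
    substrate ⇌ dormant form (K = 1.50, k = 0.164 h⁻¹)
    ring ⇌ isomer of the product (K = 0.330, k = 0.00971 h⁻¹)

- Saturday's ring and isomer of the product relax with a half-life of 0.738 d, short against the 3.0 d. With b, Saturday's ring channel reckons to 31.4 % and stands at 31.0 %; Wednesday's reckons to 12.9 % and stands at 12.7 %.

(The numbers in the tables were generated by integration with constants of no real substance.)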